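**Retrosynthetic overview**
1. The strategy rests on the tetralone benzene ring (C4a, C5, C6, C7, C8, C8a). It has OH on C7 and C8, the C1 ketone on C8a and the C4 stereocentre on C4a. Acylative closure of a 3,4-dioxygenated arene would go para to oxygen and give the 6,7-isomer, so this ring is built de novo.
2. Key disconnection at C4a–C8a and C7–C8: a 2-substituted furan supplies C4a, C5, C6, C7 and O-7, a methoxy-ynone supplies C1, C8a, C8 and O-8, and C4–C3–C2 joins them (intramolecular furan Diels–Alder benzannulation).
3. The ynone comes from a 4-furyl-4-naphthylbutanal and lithium methoxyacetylide. The butanal comes from one-carbon homologation of a 3-furyl-3-naphthylpropanoate, whose stereocentre (future C4) is set by Rh-catalysed asymmetric furyl 1,4-addition to a naphthylacrylate.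
4. The acrylate derives from 1,5-dimethoxynaphthalene by formylation, exchange of the para methyl ether for benzyl, and olefination.
5. Ring order: naphthalene and furan are bought, the cyclohexanone and oxygenated benzene rings form together in the key step, and one BCl3 treatment unmasks the target.

Key step: step 11

Assumption: the (S,S)-diene ligand is taken to deliver the furyl group to the α-si face of the acrylate, as it does with simpler enones, and this corresponds to the (S)-ester. The sense must be confirmed on a test run, and the antipodal ligand would be used if it proves opposite.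

Step 1
Reactants: 1 1,5-dimethoxynaphthalene
Product: 3 4,8-dimethoxy-1-naphthaldehyde, via aryl iminium chloride 2 (not isolated)
Conditions: POCl3, DMF, PhMe, 0 → 100 °C; then ice-water
Reagents that add atoms: N,N-dimethylformamide, CN(C)C=O; water, O
Why: Vilsmeier–Haack formylation attacks the α-position para to a methoxy group, and because the two such positions of symmetric 1 are equivalent, hydrolysis of 2 should give one aldehyde.

Step 2
Reactants: 3 4,8-dimethoxy-1-naphthaldehyde
Product: 4 4-hydroxy-8-methoxy-1-naphthaldehyde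
Conditions: NaSEt, DMF, 100 °C; then 1 M HCl
Reagents that add atoms: none
Why: SN2 O-demethylation by thiolate should select the 4-methyl ether, because only its aryloxide is conjugated with the para formyl group; Lewis acids, which would chelate CHO and the peri 8-OMe, are avoided.

Step 3
Reactants: 4 4-hydroxy-8-methoxy-1-naphthaldehyde
Product: 5 4-(benzyloxy)-8-methoxy-1-naphthaldehyde
Conditions: BnBr, K2CO3, DMF, rt
Reagents that add atoms: benzyl bromide, BrCc1ccccc1
Why: Williamson etherification of the acidic, formyl-conjugated naphthol installs a group that can later be removed without touching the naphthyl methyl ether.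

Step 4
Reactants: 5 4-(benzyloxy)-8-methoxy-1-naphthaldehyde; 6 triethyl phosphonoacetate
Product: 8 ethyl (E)-3-[4-(benzyloxy)-8-methoxynaphthalen-1-yl]acrylate, via sodium phosphonoacetate carbanion 7 (not isolated)
Conditions: NaH, THF, 0 °C → rt
Reagents that add atoms: none
Why: Horner–Wadsworth–Emmons olefination with a stabilised phosphonate anion should give the (E)-enoate by reversible addition and anti-selective elimination.

Step 5
Reactants: 8 ethyl (E)-3-[4-(benzyloxy)-8-methoxynaphthalen-1-yl]acrylate; 9 2-(furan-2-yl)-4,4,5,5-tetramethyl-1,3,2-dioxaborolane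
Product: 10 ethyl (3S)-3-[4-(benzyloxy)-8-methoxynaphthalen-1-yl]-3-(furan-2-yl)propanoate
Conditions: [RhCl(C2H4)2]2 (2.5 mol %), (S,S)-Ph-bod* (5.5 mol %), aq KOH (0.5 equiv), 1,4-dioxane–H2O 10:1, 40 °C; 9 (3 equiv) added in portions
Reagents that add atoms: none
Why: In this Hayashi–Miyaura asymmetric 1,4-addition the furyl–Rh(I) species inserts the enoate held by its α-si face in the chiral diene pocket and the oxa-π-allyl rhodium is hydrolysed, which sets the stereocentre as S, while portionwise dosing at mild temperature offsets protodeboronation.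

Step 6
Reactants: 10 ethyl (3S)-3-[4-(benzyloxy)-8-methoxynaphthalen-1-yl]-3-(furan-2-yl)propanoate
Product: 11 (3S)-3-[4-(benzyloxy)-8-methoxynaphthalen-1-yl]-3-(furan-2-yl)propanal
Conditions: DIBAL-H (1.1 equiv), CH2Cl2, −78 °C; MeOH, then aq Rochelle salt
Reagents that add atoms: none
Why: In this partial ester reduction the aluminium hemiacetal persists at −78 °C and collapses only on quench, and the stereocentre is β to the carbonyl and so cannot enolise.

Step 7
Reactants: 11 (3S)-3-[4-(benzyloxy)-8-methoxynaphthalen-1-yl]-3-(furan-2-yl)propanal; 12 (methoxymethyl)triphenylphosphonium chloride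
Product: 14 2-{(1S)-1-[4-(benzyloxy)-8-methoxynaphthalen-1-yl]-4-methoxybut-3-en-1-yl}furan (E/Z mixture), via methoxymethylidene phosphorane 13 (not isolated)
Conditions: 12, KHMDS, THF, 0 °C; then 11, −78 °C → rt
Reagents that add atoms: none
Why: The Wittig methoxymethylenation adds the missing carbon as an enol ether, and its alkene geometry is irrelevant because both isomers hydrolyse to the same aldehyde.

Step 8
Reactants: 14 2-{(1S)-1-[4-(benzyloxy)-8-methoxynaphthalen-1-yl]-4-methoxybut-3-en-1-yl}furan
Product: 15 (4S)-4-[4-(benzyloxy)-8-methoxynaphthalen-1-yl]-4-(furan-2-yl)butanal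
Conditions: 1 M aq HCl–THF 1:5, rt
Reagents that add atoms: water, O
Why: In this enol ether hydrolysis C-protonation of the acyclic enol ether is far faster than protonation of a 2-alkylfuran, so dilute acid at room temperature should free the aldehyde and leave the furan intact.

Step 9
Reactants: 15 (4S)-4-[4-(benzyloxy)-8-methoxynaphthalen-1-yl]-4-(furan-2-yl)butanal; 16 2-chloro-1,1-dimethoxyethane
Product: 19 (6S)-6-[4-(benzyloxy)-8-methoxynaphthalen-1-yl]-6-(furan-2-yl)-1-methoxyhex-1-yn-3-ol (both C3 epimers), via methoxyethyne 17 (not isolated), via lithium methoxyacetylide 18 (not isolated)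
Conditions: 16 (2 equiv), LiNEt2 (3 equiv per 16, from Et2NH/n-BuLi), THF, −78 → 0 °C; then 15, −78 °C; sat. aq NaHCO3
Reagents that add atoms: none
Why: Successive eliminations of methanol and HCl from 16 and deprotonation give the acetylide, which undergoes 1,2-addition to the aldehyde; the carbinol configuration does not matter because it is oxidised next, and the basic quench avoids Meyer–Schuster rearrangement.

Step 10
Reactants: 19 (6S)-6-[4-(benzyloxy)-8-methoxynaphthalen-1-yl]-6-(furan-2-yl)-1-methoxyhex-1-yn-3-ol
Product: 20 (6S)-6-[4-(benzyloxy)-8-methoxynaphthalen-1-yl]-6-(furan-2-yl)-1-methoxyhex-1-yn-3-one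
Conditions: activated MnO2 (excess), CH2Cl2, rt; filtration through Celite, used without chromatography
Reagents that add atoms: none
Why: MnO2 oxidation of a propargylic alcohol is neutral and heterogeneous and needs no aqueous work-up, which suits an ynol ether that is sensitive to acid and water.

Step 11
Reactants: 20 (6S)-6-[4-(benzyloxy)-8-methoxynaphthalen-1-yl]-6-(furan-2-yl)-1-methoxyhex-1-yn-3-one
Product: 22 (4S)-4-[4-(benzyloxy)-8-methoxynaphthalen-1-yl]-7-hydroxy-8-methoxy-3,4-dihydronaphthalen-1(2H)-one, via oxa-bridged cycloadduct 21 (not isolated)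
Conditions: degassed PhMe (0.01 M), BHT (0.2 equiv), 4 Å MS, sealed tube, 120 °C, dark
Reagents that add atoms: none
Why: Proposed new method: on heating, the furan of 20 should add as the 4π partner across the ynone in a strongly asynchronous [4+2] process, the unsubstituted furan α-carbon (future C7) attacking the methoxy-bearing, β-electrophilic alkyne carbon (C8) while the tether-bearing furan carbon (C4a) bonds to the α-carbon (C8a) to give 7-oxanorbornadiene 21; its C4a–O bond then ionises to a methoxy-stabilised vinylogous oxocarbenium ion, and loss of the only bridgehead hydrogen (H-7, shuttled by BHT and by phenol already formed) gives 22 irreversibly and drains the reversible cycloaddition. The closest known reaction type is the intramolecular Diels–Alder reaction of 2-alkylfurans with tethered alkynyl ketones followed by aromatising opening of the oxa-bridge to ring-fused phenols; what has not been shown is an alkoxy donor on the alkyne terminus, which lowers dienophilicity but polarises the triple bond in the matched sense. The cyclohexanone closes in the fused (type 1) mode as a six-membered ring over the four-atom link C4–C3–C2–C1, helped by the branched C4 that favours the folded rotamer, and the benzene ring is the six-carbon ring of 21 once the bridge has opened. No lasting stereocentre is created, since the bridgeheads C4a and C7 become aromatic and the furan face that reacts is therefore irrelevant, while C4 is only a spectator on the tether. The selectivity needed is regiochemical and comes from the substrate: the short tether allows only the C4a–C8a/C7–C8 pairing, and the 8-methoxy group together with the single bridgehead hydrogen allows opening only towards a C7 hydroxyl. A methyl ynol ether has no β-hydrogen for retro-ene fragmentation to a ketene and should tolerate the temperature, and high dilution over sieves limits hydration and addition of the product phenol to unreacted ynone.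

Step 12
Reactants: 22 (4S)-4-[4-(benzyloxy)-8-methoxynaphthalen-1-yl]-7-hydroxy-8-methoxy-3,4-dihydronaphthalen-1(2H)-one
Product: 23 (4S)-7,8-dihydroxy-4-(4-hydroxy-8-methoxynaphthalen-1-yl)-3,4-dihydronaphthalen-1(2H)-one
Conditions: BCl3 (6 equiv), pentamethylbenzene (3 equiv), CH2Cl2, −78 → 0 °C; then H2O
Reagents that add atoms: none
Why: In this Lewis-acid ether cleavage boron bound to the C1 carbonyl and to O-7 holds the 8-methoxy oxygen in a chelate so that chloride removes its methyl group, the benzyl ether ionises at low temperature with pentamethylbenzene trapping the benzyl cation, and the naphthyl methyl ether has no chelating neighbour and should survive at or below 0 °C.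

**Compound list**
1 | 1,5-dimethoxynaphthalene | COc1cccc2c(OC)cccc12 | starting material
2 | N-[(4,8-dimethoxynaphthalen-1-yl)methylidene]-N-methylmethanaminium chloride | COc1cccc2c(OC)ccc(C=[N+](C)C)c12.[Cl-] | intermediate
3 | 4,8-dimethoxy-1-naphthaldehyde | COc1cccc2c(OC)ccc(C=O)c12 | intermediate
4 | 4-hydroxy-8-methoxy-1-naphthaldehyde | COc1cccc2c(O)ccc(C=O)c12 | intermediate
5 | 4-(benzyloxy)-8-methoxy-1-naphthaldehyde | COc1cccc2c(OCc3ccccc3)ccc(C=O)c12 | intermediate
6 | triethyl phosphonoacetate | CCOC(=O)CP(=O)(OCC)OCC | starting material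
7 | sodium salt of triethyl phosphonoacetate (carbanion) | CCOC(=O)[CH-]P(=O)(OCC)OCC.[Na+] | intermediate
8 | ethyl (E)-3-[4-(benzyloxy)-8-methoxynaphthalen-1-yl]acrylate | COc1cccc2c(OCc3ccccc3)ccc(/C=C/C(=O)OCC)c12 | intermediate
9 | 2-(furan-2-yl)-4,4,5,5-tetramethyl-1,3,2-dioxaborolane | CC1(C)OB(c2ccco2)OC1(C)C | starting material
10 | ethyl (3S)-3-[4-(benzyloxy)-8-methoxynaphthalen-1-yl]-3-(furan-2-yl)propanoate | COc1cccc2c(OCc3ccccc3)ccc([C@@H](c3ccco3)CC(=O)OCC)c12 | intermediate
11 | (3S)-3-[4-(benzyloxy)-8-methoxynaphthalen-1-yl]-3-(furan-2-yl)propanal | COc1cccc2c(OCc3ccccc3)ccc([C@@H](c3ccco3)CC=O)c12 | intermediate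
12 | (methoxymethyl)triphenylphosphonium chloride | COC[P+](c1ccccc1)(c1ccccc1)c1ccccc1.[Cl-] | starting material
13 | (methoxymethylidene)triphenylphosphorane | COC=P(c1ccccc1)(c1ccccc1)c1ccccc1 | intermediate
14 | 2-{(1S)-1-[4-(benzyloxy)-8-methoxynaphthalen-1-yl]-4-methoxybut-3-en-1-yl}furan, E/Z mixture | COc1cccc2c(OCc3ccccc3)ccc([C@@H](c3ccco3)CC=COC)c12 | intermediate
15 | (4S)-4-[4-(benzyloxy)-8-methoxynaphthalen-1-yl]-4-(furan-2-yl)butanal | COc1cccc2c(OCc3ccccc3)ccc([C@@H](c3ccco3)CCC=O)c12 | intermediate
16 | 2-chloro-1,1-dimethoxyethane | COC(CCl)OC | starting material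
17 | methoxyethyne | COC#C | intermediate
18 | lithium methoxyacetylide | [Li]C#COC | intermediate
19 | (6S)-6-[4-(benzyloxy)-8-methoxynaphthalen-1-yl]-6-(furan-2-yl)-1-methoxyhex-1-yn-3-ol, both C3 epimers | COc1cccc2c(OCc3ccccc3)ccc([C@@H](c3ccco3)CCC(O)C#COC)c12 | intermediate
20 | (6S)-6-[4-(benzyloxy)-8-methoxynaphthalen-1-yl]-6-(furan-2-yl)-1-methoxyhex-1-yn-3-one | COc1cccc2c(OCc3ccccc3)ccc([C@@H](c3ccco3)CCC(=O)C#COC)c12 | intermediate
21 | (4S)-4-[4-(benzyloxy)-8-methoxynaphthalen-1-yl]-4a,7-epoxy-8-methoxy-3,4,4a,7-tetrahydronaphthalen-1(2H)-one, bridgehead configuration open (either diastereomer leads to 22) | COc1cccc2c(OCc3ccccc3)ccc([C@@H]3CCC(=O)C4=C(OC)C5C=CC34O5)c12 | intermediate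
22 | (4S)-4-[4-(benzyloxy)-8-methoxynaphthalen-1-yl]-7-hydroxy-8-methoxy-3,4-dihydronaphthalen-1(2H)-one | COc1cccc2c(OCc3ccccc3)ccc([C@@H]3CCC(=O)c4c3ccc(O)c4OC)c12 | intermediate
23 | (4S)-7,8-dihydroxy-4-(4-hydroxy-8-methoxynaphthalen-1-yl)-3,4-dihydronaphthalen-1(2H)-one (CNP0535815.1) | COc1cccc2c(O)ccc([C@@H]3CCC(=O)c4c3ccc(O)c4O)c12 | target

**Total step count:** 12. **Longest linear sequence:** 12 steps (from 1).

**Steps most likely to fail**

**Step 11 (new method).**
- **Risk:** the methoxy donor may make the alkyne too poor a 2π partner. The reversible cycloaddition would then never build up adduct, while the ynone is slowly lost to hydration, oligomerisation or addition of phenol.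
- **Fallback (known chemistry only, from aldehyde 15):**
  - Lithiated commercial 3,3-diethoxyprop-1-yne (n-BuLi, THF, −78 °C) is added to give (7S)-7-[4-(benzyloxy)-8-methoxynaphthalen-1-yl]-1,1-diethoxy-7-(furan-2-yl)hept-2-yn-4-ol F1.
  - MnO2 oxidation gives the acetal-bearing alkynyl ketone (7S)-7-[4-(benzyloxy)-8-methoxynaphthalen-1-yl]-1,1-diethoxy-7-(furan-2-yl)hept-2-yn-4-one F2. Its alkyne substituent is a σ-acceptor and not a π-donor.
  - Heating in toluene should give, by the established furan/alkynyl ketone cycloaddition, the oxa-bridged adduct (4S)-4-[4-(benzyloxy)-8-methoxynaphthalen-1-yl]-8-(diethoxymethyl)-4a,7-epoxy-3,4,4a,7-tetrahydronaphthalen-1(2H)-one F3.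
  - Catalytic TsOH in wet acetone opens the bridge at the quaternary bridgehead and frees the aldehyde, giving (5S)-5-[4-(benzyloxy)-8-methoxynaphthalen-1-yl]-2-hydroxy-8-oxo-5,6,7,8-tetrahydronaphthalene-1-carbaldehyde F4.
  - Dakin oxidation (sodium percarbonate, THF–H2O, 0 °C) exchanges the formyl group ortho to the phenol for hydroxyl, giving (4S)-4-[4-(benzyloxy)-8-methoxynaphthalen-1-yl]-7,8-dihydroxy-3,4-dihydronaphthalen-1(2H)-one F5.
  - Debenzylation with BCl3/pentamethylbenzene at −78 °C rejoins the route at 23.

**Step 5.**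
- **Risk:** protodeboronation of the 2-furyl boron reagent may outrun transmetalation and insertion into the hindered, peri-substituted β-aryl enoate, and facial discrimination may erode at the temperature then required.
- **Fallback (auxiliary-controlled cuprate addition, from 8):**
  - Saponification (LiOH, THF–H2O) gives (E)-3-[4-(benzyloxy)-8-methoxynaphthalen-1-yl]acrylic acid F6.
  - The mixed pivalic anhydride is coupled with (4S)-4-phenyl-1,3-oxazolidin-2-one (PivCl, Et3N, LiCl, THF) to give (4S)-3-{(E)-3-[4-(benzyloxy)-8-methoxynaphthalen-1-yl]acryloyl}-4-phenyl-1,3-oxazolidin-2-one F7.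
  - 2-Furylmagnesium bromide/CuBr·SMe2 (THF–Me2S, −40 °C) should attack the Mg-chelated s-cis imide anti to the 4-phenyl group. This gives (4S)-3-{(3S)-3-[4-(benzyloxy)-8-methoxynaphthalen-1-yl]-3-(furan-2-yl)propanoyl}-4-phenyl-1,3-oxazolidin-2-one F8, whose diastereomeric purity can be raised by crystallisation.
  - Ethanolysis (EtOMgBr, EtOH–THF, 0 °C) returns to the route at 10.

**Step 10.**
- **Risk:** the ynol ether may be lost through acid- or water-triggered processes on the oxidant surface or in handling, namely Meyer–Schuster rearrangement of the carbinol or hydration of the ynone.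
- **Fallback (acylation in place of addition/oxidation, from 15):**
  - Silver(I) oxide oxidation (AgNO3, NaOH, aq EtOH, rt), which spares the furan, gives (4S)-4-[4-(benzyloxy)-8-methoxynaphthalen-1-yl]-4-(furan-2-yl)butanoic acid F9.
  - CDI and MeNH(OMe)·HCl give (4S)-4-[4-(benzyloxy)-8-methoxynaphthalen-1-yl]-4-(furan-2-yl)-N-methoxy-N-methylbutanamide F10.
  - Lithium methoxyacetylide 18 (THF, −78 °C) is added, and inverse quench into cold phosphate buffer collapses the chelated adduct and rejoins the route at 20.

**Further compounds**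
F1 | step 11 | (7S)-7-[4-(benzyloxy)-8-methoxynaphthalen-1-yl]-1,1-diethoxy-7-(furan-2-yl)hept-2-yn-4-ol (both C4 epimers) | COc1cccc2c(OCc3ccccc3)ccc([C@@H](c3ccco3)CCC(O)C#CC(OCC)OCC)c12
F2 | step 11 | (7S)-7-[4-(benzyloxy)-8-methoxynaphthalen-1-yl]-1,1-diethoxy-7-(furan-2-yl)hept-2-yn-4-one | COc1cccc2c(OCc3ccccc3)ccc([C@@H](c3ccco3)CCC(=O)C#CC(OCC)OCC)c12
F3 | step 11 | (4S)-4-[4-(benzyloxy)-8-methoxynaphthalen-1-yl]-8-(diethoxymethyl)-4a,7-epoxy-3,4,4a,7-tetrahydronaphthalen-1(2H)-one | COc1cccc2c(OCc3ccccc3)ccc([C@@H]3CCC(=O)C4=C(C(OCC)OCC)C5C=CC34O5)c12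
F4 | step 11 | (5S)-5-[4-(benzyloxy)-8-methoxynaphthalen-1-yl]-2-hydroxy-8-oxo-5,6,7,8-tetrahydronaphthalene-1-carbaldehyde | COc1cccc2c(OCc3ccccc3)ccc([C@@H]3CCC(=O)c4c3ccc(O)c4C=O)c12
F5 | step 11 | (4S)-4-[4-(benzyloxy)-8-methoxynaphthalen-1-yl]-7,8-dihydroxy-3,4-dihydronaphthalen-1(2H)-one | COc1cccc2c(OCc3ccccc3)ccc([C@@H]3CCC(=O)c4c3ccc(O)c4O)c12
F6 | step 5 | (E)-3-[4-(benzyloxy)-8-methoxynaphthalen-1-yl]acrylic acid | COc1cccc2c(OCc3ccccc3)ccc(/C=C/C(=O)O)c12
F7 | step 5 | (4S)-3-{(E)-3-[4-(benzyloxy)-8-methoxynaphthalen-1-yl]acryloyl}-4-phenyl-1,3-oxazolidin-2-one | COc1cccc2c(OCc3ccccc3)ccc(/C=C/C(=O)N3[C@@H](c4ccccc4)COC3=O)c12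
F8 | step 5 | (4S)-3-{(3S)-3-[4-(benzyloxy)-8-methoxynaphthalen-1-yl]-3-(furan-2-yl)propanoyl}-4-phenyl-1,3-oxazolidin-2-one | COc1cccc2c(OCc3ccccc3)ccc([C@@H](c3ccco3)CC(=O)N3[C@@H](c4ccccc4)COC3=O)c12
F9 | step 10 | (4S)-4-[4-(benzyloxy)-8-methoxynaphthalen-1-yl]-4-(furan-2-yl)butanoic acid | COc1cccc2c(OCc3ccccc3)ccc([C@@H](c3ccco3)CCC(=O)O)c12
F10 | step 10 | (4S)-4-[4-(benzyloxy)-8-methoxynaphthalen-1-yl]-4-(furan-2-yl)-N-methoxy-N-methylbutanamide | COc1cccc2c(OCc3ccccc3)ccc([C@@H](c3ccco3)CCC(=O)N(C)OC)c12
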